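**Plan**

- Retrosynthesis: after removing the O-protecting groups, ring A is cut at C1'–C2' and C5'–C6' into a terminal ynone and a 1,1,3-trioxygenated butadiene. The ynone is cut at C(=O)–C≡C (acetylide plus N-methoxy-N-methylamide) and at the C6–vinyl bond (Heck). The chromanol goes back through its 3,4-epoxide to a 2H-chromene and an aryl propargyl ether.
- Enabling feature: ring A carries oxygen on C2' and C4', ortho and para to the acyl-bearing C1'. This maps onto the C1 and C3 oxygens of the diene and the carbonyl of an alkynyl ketone.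
- Forward order: ring C (the dihydropyran) is fused onto the brominated ring B by propargyl Claisen rearrangement and electrocyclisation. The enone bridge is then attached at C6 and extended to the ynone, and ring A is built last by Diels–Alder benzannulation.
- Stereochemistry: the only stereocentre, C3 (S), comes from Jacobsen–Katsuki epoxidation of the chromene followed by hydride opening at C4. The E alkene comes from the Heck reaction.

Key step: step 11

Remark on the chemistry: the (S,S)-salen manganese catalyst is assumed to give the (3S,4S)-epoxide from chromene 7, as it does from other 2,2-dimethylchromenes. Chroman locants are O1, C2 (gem-dimethyl), C3 (carbinol), C4, C4a, C5–C8, C8a; ring A locants are primed.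

**Route**

Step 1
Reactants: 1 2-(benzyloxy)phenol
Product: 2 2-(benzyloxy)-4-bromophenol
Conditions: NBS (1.0 equiv), MeCN, 0 °C
Reagents that add atoms: N-bromosuccinimide, O=C1CCC(=O)N1Br
Why: Electrophilic aromatic bromination of a phenol goes para to the free hydroxyl, the stronger donor compared with the benzyl ether, so bromine should enter C4, the carbon that becomes C6 of the chroman.

Step 2
Reactants: 2 2-(benzyloxy)-4-bromophenol; 3 3-chloro-3-methylbut-1-yne
Product: 4 2-(benzyloxy)-4-bromo-1-[(2-methylbut-3-yn-2-yl)oxy]benzene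
Conditions: 3 (1.5 equiv), DBU, CuCl2 (1 mol%), MeCN, 0 °C
Reagents that add atoms: 3-chloro-3-methylbut-1-yne 3, C#CC(C)(C)Cl
Why: Copper-catalysed propargylic substitution of the tertiary chloride by the phenoxide is the standard O-propargylation leading to aryl 1,1-dimethylpropargyl ethers and leaves the aryl bromide and the benzyl ether untouched.

Step 3
Reactants: 4 2-(benzyloxy)-4-bromo-1-[(2-methylbut-3-yn-2-yl)oxy]benzene
Product: 7 8-(benzyloxy)-6-bromo-2,2-dimethyl-2H-chromene, via ortho-allenylphenol 5 (not isolated), via ortho-quinone methide 6 (not isolated)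
Conditions: PhNEt2, 190 °C
Reagents that add atoms: none
Why: Aromatic propargyl Claisen rearrangement into the only free ortho position, enolisation to the allenylphenol, 1,5-hydrogen shift to the ortho-quinone methide and oxa-6π-electrocyclisation should close ring C in the classical thermal chromene synthesis.

Step 4
Reactants: 7 8-(benzyloxy)-6-bromo-2,2-dimethyl-2H-chromene
Product: 8 (3S,4S)-8-(benzyloxy)-6-bromo-3,4-epoxy-2,2-dimethylchromane
Conditions: (S,S)-N,N'-bis(3,5-di-tert-butylsalicylidene)-1,2-cyclohexanediaminomanganese chloride (5 mol%), 4-phenylpyridine N-oxide (20 mol%), aq. NaOCl (pH 11.3), CH2Cl2, 0 °C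
Reagents that add atoms: sodium hypochlorite, [Na+].[O-]Cl
Why: Jacobsen–Katsuki epoxidation works best on the cis-disubstituted, aryl-conjugated alkene of 2,2-dimethylchromenes, and the (S,S) ligand on trivalent manganese should direct oxygen transfer to the face that gives the (3S,4S)-epoxide, which sets C3 of the target.

Step 5
Reactants: 8 (3S,4S)-8-(benzyloxy)-6-bromo-3,4-epoxy-2,2-dimethylchromane
Product: 9 (S)-8-(benzyloxy)-6-bromo-2,2-dimethylchroman-3-ol
Conditions: LiAlH4, THF, 0 → 25 °C
Reagents that add atoms: none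
Why: Reductive epoxide opening by SN2 attack of hydride at the benzylic C4 is expected because C3 is shielded by the quaternary C2, so the C3–O bond and its S configuration are kept while C4 becomes the ring methylene.

Step 6
Reactants: 9 (S)-8-(benzyloxy)-6-bromo-2,2-dimethylchroman-3-ol
Product: 10 (S)-8-(benzyloxy)-6-bromo-3-(tert-butyldimethylsilyloxy)-2,2-dimethylchromane
Conditions: TBSOTf, 2,6-lutidine, CH2Cl2, 0 °C
Reagents that add atoms: tert-butyldimethylsilyl trifluoromethanesulfonate, CC(C)(C)[Si](C)(C)OS(=O)(=O)C(F)(F)F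
Why: Silyl ether protection of the hindered secondary alcohol with the silyl triflate and a non-nucleophilic base masks the hydroxyl against the Grignard reagent and the silyl ketene acetal diene used later.

Step 7
Reactants: 10 (S)-8-(benzyloxy)-6-bromo-3-(tert-butyldimethylsilyloxy)-2,2-dimethylchromane; 11 N-methoxy-N-methylacrylamide
Product: 12 (E)-3-[(S)-8-(benzyloxy)-3-(tert-butyldimethylsilyloxy)-2,2-dimethylchroman-6-yl]-N-methoxy-N-methylprop-2-enamide
Conditions: Pd(OAc)2 (5 mol%), P(o-tol)3 (15 mol%), Et3N, DMF, 100 °C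
Reagents that add atoms: N-methoxy-N-methylacrylamide 11, C=CC(=O)N(C)OC
Why: The Mizoroki–Heck reaction of the aryl bromide with the electron-poor acrylamide proceeds by syn carbopalladation and syn β-hydride elimination, which should give only the E alkene and deliver the three bridge carbons with the acyl carbon already at the amide oxidation level.

Step 8
Reactants: 12 (E)-3-[(S)-8-(benzyloxy)-3-(tert-butyldimethylsilyloxy)-2,2-dimethylchroman-6-yl]-N-methoxy-N-methylprop-2-enamide; 13 ethynylmagnesium bromide
Product: 15 (E)-1-[(S)-8-(benzyloxy)-3-(tert-butyldimethylsilyloxy)-2,2-dimethylchroman-6-yl]pent-1-en-4-yn-3-one, via magnesium hemiaminal chelate 14 (not isolated)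
Conditions: HC≡CMgBr (3 equiv), THF, 0 °C; inverse quench into cold 1 M aq. NaHSO4
Reagents that add atoms: ethynylmagnesium bromide 13, C#C[Mg]Br
Why: In the Weinreb ketone synthesis the acetylide adds 1,2 to the N-methoxy-N-methylamide to give a magnesium-chelated tetrahedral adduct that cannot collapse before the cold acidic quench, so over-addition is avoided and the terminal ynone is released only on work-up, with the liberated amine protonated.

Step 9
Reactants: 16 1,1-dimethoxyethene; 17 acetyl chloride
Product: 18 4,4-dimethoxybut-3-en-2-one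
Conditions: AcCl, Et3N, Et2O, 0 → 25 °C
Reagents that add atoms: acetyl chloride 17, CC(=O)Cl
Why: C-acylation of a ketene acetal is expected because its CH2 carbon is strongly nucleophilic, and loss of HCl to triethylamine then gives the push–pull enone.

Step 10
Reactants: 18 4,4-dimethoxybut-3-en-2-one
Product: 19 1,1-dimethoxy-3-(trimethylsilyloxy)buta-1,3-diene
Conditions: Me3SiCl, Et3N, ZnCl2 (cat.), benzene, 40 °C; distilled and used at once
Reagents that add atoms: chlorotrimethylsilane, C[Si](C)(C)Cl
Why: Silyl enol ether formation by soft enolisation of the methyl ketone and O-silylation converts the vinylogous ester into the 1,1,3-trioxygenated diene.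

Step 11
Reactants: 15 (E)-1-[(S)-8-(benzyloxy)-3-(tert-butyldimethylsilyloxy)-2,2-dimethylchroman-6-yl]pent-1-en-4-yn-3-one; 19 1,1-dimethoxy-3-(trimethylsilyloxy)buta-1,3-diene
Product: 22 (E)-3-[(S)-8-(benzyloxy)-3-(tert-butyldimethylsilyloxy)-2,2-dimethylchroman-6-yl]-1-(4-hydroxy-2-methoxyphenyl)prop-2-en-1-one, via cyclohexadiene cycloadduct 20 (not isolated), via aryl trimethylsilyl ether 21 (not isolated)
Conditions: 19 (2.5 equiv), toluene, 25 → 80 °C; then 0.5 M HCl, THF, 0 °C
Reagents that add atoms: 1,1-dimethoxy-3-(trimethylsilyloxy)buta-1,3-diene 19, COC(OC)=CC(=C)O[Si](C)(C)C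
Why: Diene 19 has its largest HOMO coefficient on the terminal CH2 and ynone 15 its largest LUMO coefficient on the terminal alkyne carbon, so an asynchronous, Michael-like [4+2] cycloaddition should first join these two carbons (the C5'–C6' bond) and then bond the acetal carbon to the acyl-bearing alkyne carbon (the C1'–C2' bond), giving the 1,4-cyclohexadiene 20. The closest known reaction type is the Diels–Alder benzannulation of 1,1-dialkoxy-3-silyloxybutadienes with acetylenic esters and ketones, which gives 4-hydroxy-2-alkoxyaryl carbonyl compounds. Ring A is thus closed as a six-membered carbocycle by intermolecular [4+2] cycloaddition, and it becomes aromatic when 20 loses methanol by 1,4-elimination to the aryl silyl ether 21, whose Si–O bond is hydrolysed in the dilute acid work-up. No stereocentre is created, and the C3 silyl ether, the benzyl ether and the E alkene are spectators. The step needs regioselectivity, secured by the matched polarisation of diene and ynone that places the methoxy group ortho and the hydroxyl para to the ketone, and chemoselectivity for the alkyne over the alkene of the same cross-conjugated ketone, secured because the unsubstituted sp terminus is far more electrophilic and less hindered than the β-aryl enone carbon, which the electron-rich chroman deactivates.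

Step 12
Reactants: 22 (E)-3-[(S)-8-(benzyloxy)-3-(tert-butyldimethylsilyloxy)-2,2-dimethylchroman-6-yl]-1-(4-hydroxy-2-methoxyphenyl)prop-2-en-1-one
Product: 23 (E)-3-[(S)-3-(tert-butyldimethylsilyloxy)-8-hydroxy-2,2-dimethylchroman-6-yl]-1-(2,4-dihydroxyphenyl)prop-2-en-1-one
Conditions: BCl3 (6 equiv), C6HMe5 (3 equiv), CH2Cl2, −78 → 0 °C; then MeOH, aq. NaHCO3
Reagents that add atoms: none
Why: In this Lewis acid ether cleavage, BCl3 chelated between the ketone and the 2'-methoxy oxygen should remove that methyl group as chloromethane and also ionise the 8-O-benzyl ether, whose benzyl cation is trapped by pentamethylbenzene (Friedel–Crafts benzyl transfer) so that the enone and the electron-rich rings are not benzylated. Any material that also loses the silyl group here is already 24.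

Step 13
Reactants: 23 (E)-3-[(S)-3-(tert-butyldimethylsilyloxy)-8-hydroxy-2,2-dimethylchroman-6-yl]-1-(2,4-dihydroxyphenyl)prop-2-en-1-one
Product: 24 (E)-1-(2,4-dihydroxyphenyl)-3-[(S)-3,8-dihydroxy-2,2-dimethylchroman-6-yl]prop-2-en-1-one (CNP0326608.1)
Conditions: HF·pyridine, pyridine, THF, 0 → 25 °C
Reagents that add atoms: none
Why: Fluoride-mediated desilylation under buffered, weakly acidic conditions should free the C3 hydroxyl without the base-induced chalcone–flavanone isomerisation of the 2'-hydroxychalcone and without touching the S centre.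

**Compound list**

1 | 2-(benzyloxy)phenol | Oc1ccccc1OCc1ccccc1 | starting material
2 | 2-(benzyloxy)-4-bromophenol | Oc1ccc(Br)cc1OCc1ccccc1 | intermediate
3 | 3-chloro-3-methylbut-1-yne | C#CC(C)(C)Cl | starting material
4 | 2-(benzyloxy)-4-bromo-1-[(2-methylbut-3-yn-2-yl)oxy]benzene | C#CC(C)(C)Oc1ccc(Br)cc1OCc1ccccc1 | intermediate
5 | 2-(benzyloxy)-4-bromo-6-(3-methylbuta-1,2-dien-1-yl)phenol (ortho-allenylphenol, formed in the flask) | CC(C)=C=Cc1cc(Br)cc(OCc2ccccc2)c1O | intermediate
6 | 2-(benzyloxy)-4-bromo-6-(3-methylbut-2-en-1-ylidene)cyclohexa-2,4-dien-1-one (ortho-quinone methide, formed in the flask) | CC(C)=CC=C1C=C(Br)C=C(OCc2ccccc2)C1=O | intermediate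
7 | 8-(benzyloxy)-6-bromo-2,2-dimethyl-2H-chromene | CC1(C)C=Cc2cc(Br)cc(OCc3ccccc3)c2O1 | intermediate
8 | (3S,4S)-8-(benzyloxy)-6-bromo-3,4-epoxy-2,2-dimethylchromane | CC1(C)Oc2c(OCc3ccccc3)cc(Br)cc2[C@@H]4O[C@H]14 | intermediate
9 | (S)-8-(benzyloxy)-6-bromo-2,2-dimethylchroman-3-ol | CC1(C)Oc2c(OCc3ccccc3)cc(Br)cc2C[C@@H]1O | intermediate
10 | (S)-8-(benzyloxy)-6-bromo-3-(tert-butyldimethylsilyloxy)-2,2-dimethylchromane | CC1(C)Oc2c(OCc3ccccc3)cc(Br)cc2C[C@@H]1O[Si](C)(C)C(C)(C)C | intermediate
11 | N-methoxy-N-methylacrylamide | C=CC(=O)N(C)OC | starting material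
12 | (E)-3-[(S)-8-(benzyloxy)-3-(tert-butyldimethylsilyloxy)-2,2-dimethylchroman-6-yl]-N-methoxy-N-methylprop-2-enamide | CC1(C)Oc2c(OCc3ccccc3)cc(/C=C/C(=O)N(C)OC)cc2C[C@@H]1O[Si](C)(C)C(C)(C)C | intermediate
13 | ethynylmagnesium bromide | C#C[Mg]Br | starting material
14 | bromomagnesium alkoxide of (E)-1-[(S)-8-(benzyloxy)-3-(tert-butyldimethylsilyloxy)-2,2-dimethylchroman-6-yl]-3-[methoxy(methyl)amino]pent-1-en-4-yn-3-ol (tetrahedral adduct, both carbinol epimers, formed in the flask) | CC1(C)Oc2c(OCc3ccccc3)cc(/C=C/C(O[Mg]Br)(C#C)N(C)OC)cc2C[C@@H]1O[Si](C)(C)C(C)(C)C | intermediate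
15 | (E)-1-[(S)-8-(benzyloxy)-3-(tert-butyldimethylsilyloxy)-2,2-dimethylchroman-6-yl]pent-1-en-4-yn-3-one | CC1(C)Oc2c(OCc3ccccc3)cc(/C=C/C(=O)C#C)cc2C[C@@H]1O[Si](C)(C)C(C)(C)C | intermediate
16 | 1,1-dimethoxyethene | C=C(OC)OC | starting material
17 | acetyl chloride | CC(=O)Cl | starting material
18 | 4,4-dimethoxybut-3-en-2-one | CC(=O)C=C(OC)OC | intermediate
19 | 1,1-dimethoxy-3-(trimethylsilyloxy)buta-1,3-diene | COC(OC)=CC(=C)O[Si](C)(C)C | intermediate
20 | (E)-3-[(S)-8-(benzyloxy)-3-(tert-butyldimethylsilyloxy)-2,2-dimethylchroman-6-yl]-1-[6,6-dimethoxy-4-(trimethylsilyloxy)cyclohexa-1,4-dien-1-yl]prop-2-en-1-one (cycloadduct, formed in the flask) | CC1(C)Oc2c(OCc3ccccc3)cc(/C=C/C(=O)C3=CCC(O[Si](C)(C)C)=CC3(OC)OC)cc2C[C@@H]1O[Si](C)(C)C(C)(C)C | intermediate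
21 | (E)-3-[(S)-8-(benzyloxy)-3-(tert-butyldimethylsilyloxy)-2,2-dimethylchroman-6-yl]-1-[2-methoxy-4-(trimethylsilyloxy)phenyl]prop-2-en-1-one (formed in the flask) | CC1(C)Oc2c(OCc3ccccc3)cc(/C=C/C(=O)c3ccc(O[Si](C)(C)C)cc3OC)cc2C[C@@H]1O[Si](C)(C)C(C)(C)C | intermediate
22 | (E)-3-[(S)-8-(benzyloxy)-3-(tert-butyldimethylsilyloxy)-2,2-dimethylchroman-6-yl]-1-(4-hydroxy-2-methoxyphenyl)prop-2-en-1-one | CC1(C)Oc2c(OCc3ccccc3)cc(/C=C/C(=O)c3ccc(O)cc3OC)cc2C[C@@H]1O[Si](C)(C)C(C)(C)C | intermediate
23 | (E)-3-[(S)-3-(tert-butyldimethylsilyloxy)-8-hydroxy-2,2-dimethylchroman-6-yl]-1-(2,4-dihydroxyphenyl)prop-2-en-1-one | CC1(C)Oc2c(O)cc(/C=C/C(=O)c3ccc(O)cc3O)cc2C[C@@H]1O[Si](C)(C)C(C)(C)C | intermediate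
24 | (E)-1-(2,4-dihydroxyphenyl)-3-[(S)-3,8-dihydroxy-2,2-dimethylchroman-6-yl]prop-2-en-1-one | CC1(C)Oc2c(O)cc(/C=C/C(=O)c3ccc(O)cc3O)cc2C[C@@H]1O | target

**Step count**

Total: 13 steps. Longest linear sequence: 11 steps (steps 1–8 and 11–13). The diene branch (steps 9–10) is 2 steps.

**Steps most likely to fail**

Step 11. The diene may add once in a conjugate sense without closing the ring, the ynone may oligomerise, or the moisture-sensitive diene may hydrolyse before it reacts. In that case ring A would be brought in intact instead of being built. Setting out from bromide 10, bromine–lithium exchange (n-BuLi, THF, −78 °C) and quenching with DMF should give (S)-8-(benzyloxy)-3-(tert-butyldimethylsilyloxy)-2,2-dimethylchromane-6-carbaldehyde F1. Claisen–Schmidt condensation of this aldehyde with commercial 1-(4-hydroxy-2-methoxyphenyl)ethanone (KOH, EtOH, 25 °C) should then give the E chalcone directly, rejoining the route at 22 and bypassing steps 7–11.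

Step 12. The warming needed to cleave the chelated methyl ether prolongs contact with BCl3, and boron bound at O8 next to O1 may ionise the tertiary C2–O1 bond and open ring C. The fallback removes the methyl ether from the problem. Setting out from ynone 15, the diene is replaced by one bearing a silyloxy group in place of one methoxy group. Methyl acetoacetate is silylated (Me3SiCl, Et3N) to methyl 3-(trimethylsilyloxy)but-2-enoate F2, and deprotonation and a second silylation (LDA, Me3SiCl, THF, −78 °C) give 1-methoxy-1,3-bis(trimethylsilyloxy)buta-1,3-diene F3. The same cycloaddition with 15, loss of methanol and acidic hydrolysis of both trimethylsilyl ethers should give (E)-3-[(S)-8-(benzyloxy)-3-(tert-butyldimethylsilyloxy)-2,2-dimethylchroman-6-yl]-1-(2,4-dihydroxyphenyl)prop-2-en-1-one F4. Only the benzyl ether then has to go, which BCl3 and pentamethylbenzene should achieve at −78 °C without warming, rejoining the route at 23.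

Step 8. The weakly nucleophilic acetylide may add sluggishly to the conjugated amide, and the N,O-dimethylhydroxylamine released on quench may add in a conjugate sense to the new ynone. The fallback reaches the ynone through the alcohol oxidation level. Setting out from bromide 10, a Heck reaction with acrolein diethyl acetal (Pd(OAc)2, n-Bu4NOAc, K2CO3, KCl, DMF, 90 °C) should give (S)-8-(benzyloxy)-3-(tert-butyldimethylsilyloxy)-6-[(E)-3,3-diethoxyprop-1-en-1-yl]-2,2-dimethylchromane F5. Brief treatment with dilute HCl should hydrolyse this to (E)-3-[(S)-8-(benzyloxy)-3-(tert-butyldimethylsilyloxy)-2,2-dimethylchroman-6-yl]prop-2-enal F6. Addition of ethynylmagnesium bromide 13 (THF, −78 °C) should give (E)-1-[(S)-8-(benzyloxy)-3-(tert-butyldimethylsilyloxy)-2,2-dimethylchroman-6-yl]pent-1-en-4-yn-3-ol F7 as a mixture of carbinol epimers, which does not matter. Oxidation with MnO2 (CH2Cl2, 25 °C) removes that centre and rejoins the route at 15.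

**Further compounds**

F1 | step 11 | (S)-8-(benzyloxy)-3-(tert-butyldimethylsilyloxy)-2,2-dimethylchromane-6-carbaldehyde | CC1(C)Oc2c(OCc3ccccc3)cc(C=O)cc2C[C@@H]1O[Si](C)(C)C(C)(C)C
F2 | step 12 | methyl 3-(trimethylsilyloxy)but-2-enoate (alkene geometry not defined) | COC(=O)C=C(C)O[Si](C)(C)C
F3 | step 12 | 1-methoxy-1,3-bis(trimethylsilyloxy)buta-1,3-diene (ketene acetal geometry not defined) | COC(O[Si](C)(C)C)=CC(=C)O[Si](C)(C)C
F4 | step 12 | (E)-3-[(S)-8-(benzyloxy)-3-(tert-butyldimethylsilyloxy)-2,2-dimethylchroman-6-yl]-1-(2,4-dihydroxyphenyl)prop-2-en-1-one | CC1(C)Oc2c(OCc3ccccc3)cc(/C=C/C(=O)c3ccc(O)cc3O)cc2C[C@@H]1O[Si](C)(C)C(C)(C)C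
F5 | step 8 | (S)-8-(benzyloxy)-3-(tert-butyldimethylsilyloxy)-6-[(E)-3,3-diethoxyprop-1-en-1-yl]-2,2-dimethylchromane | CCOC(OCC)/C=C/c1cc2C[C@H](O[Si](C)(C)C(C)(C)C)C(C)(C)Oc2c(OCc2ccccc2)c1
F6 | step 8 | (E)-3-[(S)-8-(benzyloxy)-3-(tert-butyldimethylsilyloxy)-2,2-dimethylchroman-6-yl]prop-2-enal | CC1(C)Oc2c(OCc3ccccc3)cc(/C=C/C=O)cc2C[C@@H]1O[Si](C)(C)C(C)(C)C
F7 | step 8 | (E)-1-[(S)-8-(benzyloxy)-3-(tert-butyldimethylsilyloxy)-2,2-dimethylchroman-6-yl]pent-1-en-4-yn-3-ol (both carbinol epimers) | CC1(C)Oc2c(OCc3ccccc3)cc(/C=C/C(O)C#C)cc2C[C@@H]1O[Si](C)(C)C(C)(C)C
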